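We count product per mM of coupling partner, not in percent of substrate.

in all of them: free catalyst 15 µM

| run | left-handed substrate | right-handed substrate | coupling partner | remark | time |
|---|---|---|---|---|---|
| grey | 10 mM | 10 mM | 10 mM | run made earlier |  |
| green | 10 mM | 10 mM | 40 mM | run made earlier |  |
| amber | 20 mM | 20 mM | 20 mM | run made earlier |  |
| flask | 10 mM | 10 mM | 20.0 mM |  | 50 min |

- grey (time / min: left-handed product / %, right-handed product / %): 12.0: 26.3, 3.8; 25.0: 26.9, 2.4; 40.0: 26.2, 3.2; 50.0: 26.7, 3.4; 60.0: 26.3, 3.4
- green (time / min: left-handed product / %, right-handed product / %): 5.00: 71.5, 10.2; 15.0: 71.8, 10.1; 30.0: 71.3, 10.3; 40.0: 71.6, 10.2; 60.0: 70.6, 10.0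
- amber (time / min: left-handed product / %, right-handed product / %): 5.00: 33.7, 4.2; 10.0: 33.9, 3.9; 15.0: 34.0, 3.7; 30.0: 33.7, 3.7; 60.0: 34.3, 4.9

(standard deviation of a reading: 0.5 percentage points)

- free catalyst is single-handed; left-handed substrate and right-handed substrate are mirror images of each other, charged as a racemate, each of them at the stated concentration
- an excess is below zero if the other one leads

1. left-handed product and right-handed product together, in percent of the left-handed substrate and right-handed substrate charged together, at 50 min
2. excess of left-handed product over right-handed product in the product at 50 min
3. whether the exchange between left-handed substrate and right-handed substrate keeps pace with the reaction: how far the product's excess at 50 min gets from its value without exchange to its value with instant exchange (above 80% keeps pace, below 20% hardly takes part, else lags behind)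

1. Grey and green sit flat from their first readings, so we average them: grey's plateau is 29.7% and green's 81.5%.

2. In grey, 59.4% of the coupling partner charged ends as product: this is the partner's share. In green it is 40.8%. Substrates and catalyst match in grey, green and the flask, so we assume that in these three each further mM of partner buys no more product than the one before.

3. Bound from above: the flask holds more partner than grey, so under that assumption its share stays at or under grey's, and its yield at or under 59.4%.

4. Bound from below: green's share gives 40.8%. The same assumption tightens this to the straight line from grey to green, 47.0%.

5. Our number: the flask's partner is twice grey's, and green's is twice the flask's, so in logarithms the flask sits midway. The geometric mean of the plateaus gives 49.2%.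

6. Green's left-handed product, 14.3 mM, exceeds the 10 mM of left-handed substrate charged, so the substrates exchange. Grey's reading at 50.0 min shows an excess of 77.4%.

7. The forecast says 53%, above our 49.2% but inside the bracket, with excess 77% and keeps pace, reasoning that “the reaction stops before substrate runs out”.

8. The flask gives 53.5%, excess 76.8%, and keeps pace.

    coupling partner + free catalyst + left-handed substrate → free catalyst + left-handed product (k = 5.20 × 10⁵ M⁻² s⁻¹)
    coupling partner + free catalyst + right-handed substrate → free catalyst + right-handed product (k = 62000 M⁻² s⁻¹)
    left-handed substrate ⇌ right-handed substrate (k = 0.250 s⁻¹)
    free catalyst → spent catalyst A (k = 0.00440 s⁻¹)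
    2 free catalyst → spent catalyst B (k = 1800 M⁻¹ s⁻¹)
    coupling partner → decomposed reagent (k = 0.0280 s⁻¹)

The flask's share came to 53.5%, below grey's 59.4%. By 5.00 min, coupling and decomposition had run together until coupling partner, the limiting reagent, stood at 0%, with 9.30 mM of decomposed reagent, while the substrates stood equal at 23.3% each. Afterwards the remaining free catalyst, 2.67%, went on disappearing, spent catalyst A rising from 18.8% to 21.1%, while left-handed product stayed at 47.3% and right-handed at 6.21%; the product's excess had gone 86% of the way from its value without exchange to its value with instant exchange. A neighbour flask with 12 mM of coupling partner gets a ceiling of 35.7% from grey's share and a floor of 33.2% from the line, and it gives 35.2%.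

Readings and results were computed with made-up constants, and the scatter is random.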